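**Retrosynthetic overview**

1. Germacrane numbering is used: ring C1–C10, ether O between C5 and C10, lactone C12(=O)–O–C6 with C11=C13, ester on O-8, C14 = methyl on C10, C15 = ester carbon on C4. Last disconnections: C11=C13 from a 13-dimethylamino adduct (masked α-methylene lactone), and the C3=C4 enoate from a C3 ketone after hydrogenation of C1=C2.
2. Key disconnection: C1–C2 and C4–C5 together. At the β-keto ester level C2–C3–C4–C15 is methyl acetoacetate; its two nucleophilic carbons (C4 active methylene, C2 methyl) meet two aldehyde carbons, C5 and C1, of an acyclic hydroxy dialdehyde.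
3. Enabling feature: in the oxepine ring (O, C10, C1, C2, C3, C4, C5) the carbons C5 and C1 flank the bridging oxygen 1,4 (C5–O–C10–C1) and the C3=C4–C15 enoate lies between them. An oxygen-linked 1,4-dialdehyde plus a β-keto ester is therefore a Robinson–Schöpf-type double-condensation retron; the tertiary C10–OH closes the oxepane ring (O, C5–C10) on the way and dictates C5.
4. The dialdehyde comes from a three-component union at C8 (1,3-dithiane linchpin) of (S)-2-methylglycidol (C1, C9, C10, C14), (S)-5-(hydroxymethyl)butenolide (C5, C6, C7, C11, C12) and Eschenmoser's salt (C13). C8 is set by directed asymmetric hydrogenation and acylated early with the epoxy acid from Sharpless epoxidation of tiglyl alcohol.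
5. Ring order: γ-lactone (chiral pool) → oxepane and oxepine together in the key step (this closes the ten-membered carbocycle as an 11-oxabicyclo[4.4.1]undecane) → exocyclic methylene last.

Key step: step 12

Remark: the acyl group on O-8 is read from the SMILES as (2S,3R)-2,3-dimethyloxirane-2-carboxylate (the two methyl groups cis), i.e. the epoxide of a tiglate, and is made as such.

**Route**

Step 1
Reactants: 1 (S)-2-methylglycidol
Product: 2 (R)-tert-butyldimethyl[(2-methyloxiran-2-yl)methoxy]silane
Conditions: TBSCl, imidazole, CH2Cl2, 0 °C → rt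
Reagents that add atoms: tert-butyldimethylsilyl chloride, C[Si](C)(Cl)C(C)(C)C
Why: Silyl ether formation under imidazole avoids alkoxide formation (no Payne rearrangement), so the future C10 stereocentre is untouched.

Step 2
Reactants: 2 silyl epoxide; 3 1,3-dithiane
Product: 4 (2R)-1-[(tert-butyldimethylsilyl)oxy]-3-(1,3-dithian-2-yl)-2-methylpropan-2-ol
Conditions: 3, n-BuLi, THF, −30 °C; then 2, −30 → 0 °C; H2O
Reagents that add atoms: none
Why: Corey–Seebach alkylation: 2-lithio-1,3-dithiane should open the 2,2-disubstituted epoxide by SN2 attack at the unsubstituted CH2 (future C9), leaving the C10–O bond and its configuration intact.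

Step 3
Reactants: 5 (5S)-5-(hydroxymethyl)furan-2(5H)-one
Product: 6 (5S)-5-{[(tert-butyldimethylsilyl)oxy]methyl}furan-2(5H)-one
Conditions: TBSCl, imidazole, CH2Cl2, 0 °C → rt
Reagents that add atoms: tert-butyldimethylsilyl chloride, C[Si](C)(Cl)C(C)(C)C
Why: Standard silyl ether formation; the C6 stereocentre comes from the chiral pool and is not touched.

Step 4
Reactants: 4 hydroxy dithiane; 6 silyl butenolide; 7 N,N-dimethylmethyleneiminium iodide (Eschenmoser's salt)
Product: 8 all-trans 3-[(dimethylamino)methyl]-4-(2-substituted-1,3-dithian-2-yl) lactone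
Conditions: 4, n-BuLi (2.1 equiv), THF, −30 → 0 °C; DMPU, −78 °C, then 6; then 7, −78 → −20 °C; H2O
Reagents that add atoms: none
Why: Corey–Seebach umpolung in a Michael/Mannich sequence: the dilithio derivative of 4 should add 1,4 to the butenolide anti to the C6 side chain (sets C7), and the lactone enolate should be aminomethylated anti to the new C7 substituent (the C11 centre is destroyed later).

Step 5
Reactants: 8 dithiane lactone
Product: 9 C8 ketone (β-hydroxy ketone)
Conditions: I2, NaHCO3, acetone/H2O, 0 °C
Reagents that add atoms: water, O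
Why: Buffered oxidative hydrolysis of the dithioacetal should unmask the C8 ketone without touching the silyl ethers, the lactone or the amine.

Step 6
Reactants: 9 β-hydroxy ketone
Product: 10 C8/C10 anti-diol (8R)
Conditions: H2 (50 atm), RuCl2[(S)-BINAP] (cat.), EtOH, 40 °C
Reagents that add atoms: none
Why: Noyori asymmetric hydrogenation of a β-hydroxy ketone: the C10 hydroxyl chelates ruthenium and the (S)-BINAP ligand should select the face that gives the 8R alcohol (1,3-anti to the C10 oxygen).

Step 7
Reactants: 11 (E)-2-methylbut-2-en-1-ol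
Product: 12 [(2R,3R)-2,3-dimethyloxiran-2-yl]methanol
Conditions: Ti(OiPr)4 (cat.), D-(−)-diethyl tartrate (cat.), t-BuOOH, 4 Å MS, CH2Cl2, −20 °C
Reagents that add atoms: tert-butyl hydroperoxide, CC(C)(C)OO
Why: Sharpless asymmetric epoxidation: the D-(−)-tartrate catalyst should deliver oxygen to the face that gives the (2R,3R)-epoxy alcohol, and the E-alkene geometry fixes the cis relation of the two methyl groups.

Step 8
Reactants: 12 epoxy alcohol
Product: 13 (2S,3R)-2,3-dimethyloxirane-2-carboxylic acid
Conditions: TEMPO (cat.), PhI(OAc)2, MeCN/H2O, rt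
Reagents that add atoms: water, O
Why: Nitroxyl-catalysed oxidation of the primary alcohol through the aldehyde hydrate to the acid runs near neutral pH and should leave the epoxide and both stereocentres intact.

Step 9
Reactants: 10 anti-diol; 13 epoxy acid
Product: 15 C8 (2S,3R)-2,3-dimethyloxirane-2-carboxylate of 10, via mixed anhydride 14 (not isolated)
Conditions: 13, 2,4,6-Cl3C6H2COCl, Et3N, THF, rt; then 10, DMAP, toluene, 40 °C
Reagents that add atoms: none
Why: Yamaguchi esterification should acylate the secondary C8 hydroxyl selectively, since the tertiary C10 hydroxyl is unreactive; no stereocentre is affected.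

Step 10
Reactants: 15 bis-silyl ether
Product: 16 triol (C5–OH, C1–OH, C10–OH)
Conditions: HF·pyridine, pyridine, THF, 0 °C → rt
Reagents that add atoms: none
Why: Buffered fluoride cleavage of the two primary silyl ethers should be tolerated by the glycidic ester, the lactone and the amine.

Step 11
Reactants: 16 triol
Product: 17 hydroxy dialdehyde (C5 and C1 as CHO)
Conditions: Dess–Martin periodinane, NaHCO3, CH2Cl2, 0 °C → rt; crude 17 used at once
Reagents that add atoms: none
Why: Dess–Martin oxidation should convert both primary alcohols to aldehydes while the tertiary alcohol cannot react, and the buffered, amine-free conditions avoid epimerisation at C6.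

Step 12
Reactants: 17 hydroxy dialdehyde; 18 methyl acetoacetate
Product: 21 bridged dienol ester (11-oxabicyclo[4.4.1] core with C1=C2 and enolised C3 ketone), via Knoevenagel adduct 19 (not isolated), via oxa-Michael adduct 20 (not isolated)
Conditions: 18 (1.05 equiv), piperidine (0.2 equiv), AcOH (0.4 equiv), 4 Å MS, CH2Cl2, 0 → 40 °C
Reagents that add atoms: none
Why: Proposed new method: piperidinium acetate condenses the active methylene (future C4) of 18 with the unhindered C5 aldehyde (Knoevenagel, 19), the tertiary C10 hydroxyl adds reversibly to C5 of the alkylidene (oxa-Michael, 20), and the methyl ketone carbon (future C2), as its enamine or enol, then attacks the non-enolisable C1 aldehyde and dehydrates irreversibly, which pulls the preceding equilibria forward. The closest known reaction types are the Knoevenagel/oxa-Michael C-glycosylation of lactols and hydroxy aldehydes with β-dicarbonyl compounds (Lubineau and Maitland–Japp reactions) and the amine-mediated intramolecular aldol condensation of an acetoacetate methyl ketone (Hagemann ester and Robinson–Schöpf double condensations). The oxepane ring (O, C5, C6, C7, C8, C9, C10) closes by 7-exo-trig oxa-Michael addition and the oxepine ring (O, C10, C1, C2, C3, C4, C5) by 7-(enolendo)-exo-trig aldol condensation, which together complete the ten-membered carbocycle as an 11-oxabicyclo[4.4.1]undecane. C5 is the only new stereocentre and is set by C10: the oxa-Michael step is reversible and only the C5 epimer whose C4 arm is cis to the C10 formyl group can bridge, while C4 is held as the chelated enol. The step needs regioselectivity (C4 to C5 and C2 to C1, not the reverse); it is secured by the acidity order of 18 (C4–H far above C2–H), by the neopentyl, α-quaternary C1 aldehyde being slow in intermolecular condensation and unable to give a productive oxa-Michael closure (a three-membered ring would result), and by the reversibility of any wrong Knoevenagel adduct.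

Step 13
Reactants: 21 bridged dienol ester
Product: 22 1,2-dihydro β-keto ester (chelated enol)
Conditions: H2 (1 atm), RhCl(PPh3)3 (cat.), toluene/EtOH, rt
Reagents that add atoms: none
Why: Homogeneous hydrogenation should saturate only the disubstituted C1=C2 bond, leave the tetrasubstituted enol, and avoid hydrogenolysis of the allylic C10–O bond.

Step 14
Reactants: 22 β-keto ester
Product: 23 C3 enol triflate
Conditions: NaH, PhNTf2, THF, 0 °C → rt
Reagents that add atoms: N-phenylbis(trifluoromethanesulfonimide), O=S(=O)(N(c1ccccc1)S(=O)(=O)C(F)(F)F)C(F)(F)F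
Why: O-Sulfonylation of the sodium enolate of the β-keto ester should give the C3 enol triflate regiospecifically, with the C3=C4 position fixed by the ester.

Step 15
Reactants: 23 enol triflate
Product: 24 C3=C4 enoate (13-dimethylamino-11,13-dihydro target)
Conditions: Pd(OAc)2 (cat.), PPh3, HCO2H, n-Bu3N, DMF, rt → 40 °C
Reagents that add atoms: none
Why: Palladium-catalysed formate reduction of the vinyl triflate (oxidative addition, formate exchange, decarboxylation, reductive elimination) should give the enoate, whose geometry is fixed by the seven-membered ring.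

Step 16
Reactants: 24 amino lactone
Product: 26 target CNP0240298.1, via methiodide 25 (not isolated)
Conditions: MeI, MeCN, rt; then aq. NaHCO3/EtOAc, rt
Reagents that add atoms: none
Why: Quaternisation of the amine followed by Hofmann-type E1cB elimination under bicarbonate should unveil the C11=C13 α-methylene lactone under conditions that spare the epoxide, both esters and the enoate.

**Compound list**

1 | (S)-2-methylglycidol, (2S)-(2-methyloxiran-2-yl)methanol | O1C[C@]1(C)CO | starting material
2 | (R)-tert-butyldimethyl[(2-methyloxiran-2-yl)methoxy]silane | O1C[C@]1(C)CO[Si](C)(C)C(C)(C)C | intermediate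
3 | 1,3-dithiane | C1CSCSC1 | starting material
4 | (2R)-1-[(tert-butyldimethylsilyl)oxy]-3-(1,3-dithian-2-yl)-2-methylpropan-2-ol | S1CCCSC1C[C@](O)(C)CO[Si](C)(C)C(C)(C)C | intermediate
5 | (5S)-5-(hydroxymethyl)furan-2(5H)-one | O=C1O[C@H](CO)C=C1 | starting material
6 | (5S)-5-{[(tert-butyldimethylsilyl)oxy]methyl}furan-2(5H)-one | O=C1O[C@H](CO[Si](C)(C)C(C)(C)C)C=C1 | intermediate
7 | N,N-dimethylmethyleneiminium iodide (Eschenmoser's salt) | C=[N+](C)C.[I-] | starting material
8 | (3R,4S,5S)-5-{[(tert-butyldimethylsilyl)oxy]methyl}-4-{2-[(2R)-3-[(tert-butyldimethylsilyl)oxy]-2-hydroxy-2-methylpropyl]-1,3-dithian-2-yl}-3-[(dimethylamino)methyl]oxolan-2-one (all-trans lactone) | CN(C)C[C@@H]1C(=O)O[C@H](CO[Si](C)(C)C(C)(C)C)[C@H]1C2(SCCCS2)C[C@](O)(C)CO[Si](C)(C)C(C)(C)C | intermediate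
9 | (3R,4S,5S)-4-[(3R)-4-[(tert-butyldimethylsilyl)oxy]-3-hydroxy-3-methylbutanoyl]-5-{[(tert-butyldimethylsilyl)oxy]methyl}-3-[(dimethylamino)methyl]oxolan-2-one | CN(C)C[C@@H]1C(=O)O[C@H](CO[Si](C)(C)C(C)(C)C)[C@H]1C(=O)C[C@](O)(C)CO[Si](C)(C)C(C)(C)C | intermediate
10 | (3R,4R,5S)-4-[(1R,3R)-4-[(tert-butyldimethylsilyl)oxy]-1,3-dihydroxy-3-methylbutyl]-5-{[(tert-butyldimethylsilyl)oxy]methyl}-3-[(dimethylamino)methyl]oxolan-2-one (C8/C10 anti-diol) | CN(C)C[C@@H]1C(=O)O[C@H](CO[Si](C)(C)C(C)(C)C)[C@H]1[C@H](O)C[C@](O)(C)CO[Si](C)(C)C(C)(C)C | intermediate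
11 | (E)-2-methylbut-2-en-1-ol (tiglyl alcohol) | C/C=C(\C)CO | starting material
12 | [(2R,3R)-2,3-dimethyloxiran-2-yl]methanol | OC[C@@]1(C)O[C@@H]1C | intermediate
13 | (2S,3R)-2,3-dimethyloxirane-2-carboxylic acid | OC(=O)[C@@]1(C)O[C@@H]1C | intermediate
14 | (2S,3R)-2,3-dimethyloxirane-2-carboxylic 2,4,6-trichlorobenzoic anhydride | O=C(OC(=O)[C@@]1(C)O[C@@H]1C)c1c(Cl)cc(Cl)cc1Cl | intermediate (not isolated)
15 | (1R,3R)-4-[(tert-butyldimethylsilyl)oxy]-1-[(2S,3R,4R)-2-{[(tert-butyldimethylsilyl)oxy]methyl}-4-[(dimethylamino)methyl]-5-oxooxolan-3-yl]-3-hydroxy-3-methylbutyl (2S,3R)-2,3-dimethyloxirane-2-carboxylate | CN(C)C[C@@H]1C(=O)O[C@H](CO[Si](C)(C)C(C)(C)C)[C@H]1[C@H](OC(=O)[C@@]2(C)O[C@@H]2C)C[C@](O)(C)CO[Si](C)(C)C(C)(C)C | intermediate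
16 | (1R,3R)-1-[(2S,3R,4R)-4-[(dimethylamino)methyl]-2-(hydroxymethyl)-5-oxooxolan-3-yl]-3,4-dihydroxy-3-methylbutyl (2S,3R)-2,3-dimethyloxirane-2-carboxylate | CN(C)C[C@@H]1C(=O)O[C@H](CO)[C@H]1[C@H](OC(=O)[C@@]2(C)O[C@@H]2C)C[C@](O)(C)CO | intermediate
17 | (1R,3R)-1-[(2S,3R,4R)-4-[(dimethylamino)methyl]-2-formyl-5-oxooxolan-3-yl]-3-hydroxy-3-methyl-4-oxobutyl (2S,3R)-2,3-dimethyloxirane-2-carboxylate (hydroxy dialdehyde, C5 and C1 as CHO) | CN(C)C[C@@H]1C(=O)O[C@H](C=O)[C@H]1[C@H](OC(=O)[C@@]2(C)O[C@@H]2C)C[C@](O)(C)C=O | intermediate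
18 | methyl acetoacetate (methyl 3-oxobutanoate) | COC(=O)CC(C)=O | starting material
19 | Knoevenagel adduct: C4=C5 alkylidene acetoacetate of 17 (E/Z mixture, C1 aldehyde and C10–OH still free) | CN(C)C[C@@H]1C(=O)O[C@H](C=C(C(C)=O)C(=O)OC)[C@H]1[C@H](OC(=O)[C@@]2(C)O[C@@H]2C)C[C@](O)(C)C=O | intermediate (not isolated)
20 | oxa-Michael adduct: 2,7-cis-oxepane (O, C5–C10) carrying the acetoacetate unit on C5 cis to the formyl group on C10; C4 epimers/enol | CN(C)C[C@@H]1C(=O)O[C@H]2[C@H]1[C@H](OC(=O)[C@@]3(C)O[C@@H]3C)C[C@](C)(C=O)O[C@@H]2C(C(C)=O)C(=O)OC | intermediate (not isolated)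
21 | methyl (5R,6S,7R,8R,10R,11R)-13-(dimethylamino)-8-{[(2S,3R)-2,3-dimethyloxirane-2-carbonyl]oxy}-5,10-epoxy-3-hydroxy-11,13-dihydrogermacra-1,3-dien-12,6-olid-15-oate (chelated enol of the C3 ketone) | CN(C)C[C@@H]1C(=O)O[C@H]2[C@H]1[C@H](OC(=O)[C@@]3(C)O[C@@H]3C)C[C@]1(C)C=CC(O)=C(C(=O)OC)[C@H]2O1 | intermediate
22 | methyl (5R,6S,7R,8R,10S,11R)-13-(dimethylamino)-8-{[(2S,3R)-2,3-dimethyloxirane-2-carbonyl]oxy}-5,10-epoxy-3-hydroxy-11,13-dihydrogermacr-3-en-12,6-olid-15-oate (enol of the β-keto ester) | CN(C)C[C@@H]1C(=O)O[C@H]2[C@H]1[C@H](OC(=O)[C@@]3(C)O[C@@H]3C)C[C@]1(C)CCC(O)=C(C(=O)OC)[C@H]2O1 | intermediate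
23 | C3 enol triflate of 22 (5R,6S,7R,8R,10S,11R) | CN(C)C[C@@H]1C(=O)O[C@H]2[C@H]1[C@H](OC(=O)[C@@]3(C)O[C@@H]3C)C[C@]1(C)CCC(OS(=O)(=O)C(F)(F)F)=C(C(=O)OC)[C@H]2O1 | intermediate
24 | methyl (5R,6S,7R,8R,10S,11R)-13-(dimethylamino)-8-{[(2S,3R)-2,3-dimethyloxirane-2-carbonyl]oxy}-5,10-epoxy-11,13-dihydrogermacr-3-en-12,6-olid-15-oate | CN(C)C[C@@H]1C(=O)O[C@H]2[C@H]1[C@H](OC(=O)[C@@]3(C)O[C@@H]3C)C[C@]1(C)CCC=C(C(=O)OC)[C@H]2O1 | intermediate
25 | N-methyl quaternary ammonium iodide of 24 | C[N+](C)(C)C[C@@H]1C(=O)O[C@H]2[C@H]1[C@H](OC(=O)[C@@]3(C)O[C@@H]3C)C[C@]1(C)CCC=C(C(=O)OC)[C@H]2O1.[I-] | intermediate (not isolated)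
26 | CNP0240298.1, methyl (5R,6S,7R,8R,10S)-8-{[(2S,3R)-2,3-dimethyloxirane-2-carbonyl]oxy}-5,10-epoxygermacra-3,11(13)-dien-12,6-olid-15-oate | C=C1C(=O)O[C@H]2[C@H]1[C@H](OC(=O)[C@@]1(C)O[C@@H]1C)C[C@]1(C)CCC=C(C(=O)OC)[C@H]2O1 | target

**Step count and risks**

Total step count: 16. Longest linear sequence: 13 steps (steps 1, 2, 4, 5, 6, 9, 10, 11, 12, 13, 14, 15, 16).

Steps most likely to fail, riskiest first:

Step 12 (Proposed new method). The reversible oxa-Michael closure by the tertiary C10 hydroxyl may lie too far on the open side and the aldol closure may be too slow. The alkylidene intermediate could then be drained by addition of a second acetoacetate, by amine-mediated aldolisation from C6, or by α-ketol rearrangement of the C10/C1 hydroxy aldehyde. The fallback uses known chemistry and replaces the aldol closure by an olefination. It sets out from 17: condensation with methyl 4-(diethoxyphosphoryl)-3-oxobutanoate under the same buffered piperidine conditions at 0 °C should give, by the established Knoevenagel/oxa-Michael pattern, the oxepane keto phosphonate aldehyde F1. Its dianion (NaH, 2 equiv, THF, 0 °C) should then close the oxepine ring by an intramolecular Horner–Wadsworth–Emmons reaction. This closure is irreversible, selects the bridging C5 epimer in the same way, and returns to the route at 21.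

Step 4. Proton transfer from the γ-position (C6–H) of butenolide 6 to the hindered dilithio species, 1,2-addition to the lactone carbonyl, or incomplete capture of the enolate by the iminium salt may compete with the tandem process. The fallback abandons the one-flask dianion union for a protected, mono-anionic and stepwise sequence. It sets out from 4: silylation of the tertiary alcohol (TMSCl, imidazole) gives the trimethylsilyl ether F2. Its lithio derivative (t-BuLi, THF/DMPU, −78 °C) is added to 6 and the enolate is simply protonated, giving the trans lactone F3. In a separate operation the lactone enolate of F3 (LDA, THF, −78 °C) is aminomethylated with 7 to give F4. Mild acid methanolysis (citric acid, MeOH) removes the tertiary trimethylsilyl ether and returns to the route at 8.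

Step 6. Slow hydrogenation of the hindered ketone, or a mismatch between the catalyst and the existing stereocentres, may give poor facial selectivity at C8. The fallback changes from chemocatalytic hydrogenation to an enzymatic carbonyl reduction: a ketoreductase selected from a screening panel (NADPH recycling with isopropanol, aqueous buffer/DMSO, 30 °C) reduces 9 directly to 10 under enzyme control. No new compound is made.

**Further compounds**

F1 | step 12 | oxepane keto phosphonate aldehyde: the analogue of 20 in which the acetoacetate methyl group carries a diethoxyphosphoryl group (C4 epimers/enol) | CN(C)C[C@@H]1C(=O)O[C@H]2[C@H]1[C@H](OC(=O)[C@@]3(C)O[C@@H]3C)C[C@](C)(C=O)O[C@@H]2C(C(=O)CP(=O)(OCC)OCC)C(=O)OC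
F2 | step 4 | trimethylsilyl ether of 4, (2R)-configured | S1CCCSC1C[C@](O[Si](C)(C)C)(C)CO[Si](C)(C)C(C)(C)C
F3 | step 4 | trans-4,5-disubstituted lactone from conjugate addition of lithiated F2 to 6 (no aminomethyl group) | C1C(=O)O[C@H](CO[Si](C)(C)C(C)(C)C)[C@H]1C2(SCCCS2)C[C@](O[Si](C)(C)C)(C)CO[Si](C)(C)C(C)(C)C
F4 | step 4 | trimethylsilyl ether of 8 | CN(C)C[C@@H]1C(=O)O[C@H](CO[Si](C)(C)C(C)(C)C)[C@H]1C2(SCCCS2)C[C@](O[Si](C)(C)C)(C)CO[Si](C)(C)C(C)(C)C
F0 | step 6 | none | none
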